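## The problem

The target (23) joins two stereochemical domains through a CH2–CH2 bridge. One is a cis-fused 1,4,4a,7,8,8a-hexahydronaphthalene: ring A (C4a, C5, C6, C7, C8, C8a) holds the trisubstituted C5=C6 alkene, and ring B (C1, C2, C3, C4, C4a, C8a) holds the tetrasubstituted C2=C3 alkene next to the quaternary C1. The other is a 1,2-dioxane with a quaternary peroxy carbon (C6), a secondary peroxy carbon (C3) and, outside the ring, the α-carbon of a propanoic acid.

The two ring-fusion centres (4aR, 8aS) fix each other once the cis junction exists. They lie five bonds from the nearest dioxane centre and cannot control it, so two enantiopure halves must be joined. Inside the dioxane, propanoate C2 and ring C3 are neighbours (anti). C6 sits 1,4 to C3 and carries two groups of nearly equal size (CH3, CH2R), so C6 cannot steer C3; C3 and C2 need reagent control.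

The octalin is the harder half to build. It needs a cis junction, two alkenes in fixed positions, a tetrasubstituted alkene flanked by a quaternary carbon, and a carbon substituent on that alkene carbon (C2) as the only point of attachment.

The O–O bond does not survive phosphines, hydride, dissolving metals or low-valent metals in excess. Base can trigger Kornblum–DeLaMare cleavage at C3–H or retro-oxa-Michael opening through the ester enolate. The octalin alkenes would not survive singlet oxygen, radical hydroperoxidation or strong acid, so the peroxide must be made on a fragment that lacks them.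

The feature that opens the problem is the array C6=C5–C4a–C4–C3=C2 with C1 fully substituted. If the bond from C2 to the linker is replaced by C2–O, this array is the δ,ε-unsaturated enolate that an anionic oxy-Cope rearrangement delivers. The cis junction is what the boat-shaped [3,3] shift of a 2-alkenylbicyclo[2.2.2]oct-5-en-2-olate gives. The bicycle in turn comes from a dearomatized phenol and ethylene.

## Retrosynthesis

**23 ⇒ 22 ⇒ 9 + 20.** After ester release, the bond between octalin C2 (sp2) and the linker CH2 is cut. The neighbouring cuts are worse. Cutting at dioxane C6 would need a peroxide-bearing carbanion or a late quaternary C–O bond, and cutting the CH2–CH2 bond is an sp3–sp3 coupling. The chosen cut gives an enol triflate (9) and a vinyl-dioxane (20), each holding one stereochemical domain. The forward step (hydroboration, B-alkyl Suzuki–Miyaura coupling) must tolerate the O–O bond and a hindered triflate.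

**9 ⇒ 6.** Retro-[3,3]: the C4–C4a bond is cut and C2 is rejoined to C6. This bond is not in the target; it is made on purpose and broken in the key step. The precursor is the bicyclo[2.2.2]octenol 6. The forward step must give the cis junction, the C5=C6 alkene, and a regiodefined tetrasubstituted enolate that is trapped as triflate 9. The rearrangement does all three by its mechanism, which no stepwise annulation of ring B onto ring A would.

**6 ⇒ 5 ⇒ 4 ⇒ 3 ⇒ 1.** The C2–isopropenyl bond is cut (1,2-addition to ketone 5). The two bonds from the bridgeheads to the ethano bridge are cut (Diels–Alder of dienone 3 with ethylene). One C–CH3 bond is cut (ortho-methylation of 2,6-dimethylphenol 1, a dearomatization). Ethylene raises no regio- or endo/exo question. The price is a racemate (4), resolved at the smallest possible intermediate to give 5.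

**20 ⇒ 19 ⇒ 18 ⇒ 17 ⇒ 14 + 15.** The vinyl group comes from aldehyde 19 and the aldehyde from the acetonide 18. The C3–C(α) bond is then cut: a peroxycarbenium ion from methyl peroxyacetal 14 is joined to the titanium enolate of thioimide 15. One bond sets both C3 and propanoate C2 under auxiliary control, which is needed because C6 cannot direct C3.

**14 ⇒ 12 ⇒ 11 ⇒ 10.** The acetal carbon is a latent aldehyde (ozonolysis of the prenyl group). The tertiary C–OO bond comes from perhydrolysis of an epoxide with inversion. The epoxide comes from Sharpless epoxidation of geraniol (10), which supplies dioxane C3 to C6, the C6 methyl and the carbon that becomes the vinyl CH.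

## Roads not taken

**Alternative 1:** (the most obvious) Keep the whole carbon skeleton and cut both C–O bonds of the dioxane last. Forward key step: Co(acac)2/O2/Et3SiH hydroperoxysilylation of a side-chain 1,1-disubstituted alkene, then 6-exo oxa-Michael closure of hydroperoxy enoate A1. Radical hydroperoxidation cannot tell the side-chain alkene from the tri- and tetrasubstituted octalin alkenes. C6 is formed without control, and C3/C2 arise by reversible conjugate addition and protonation, so up to eight diastereomers form that the remote ring-fusion centres cannot bias. The chosen plan makes the peroxide on a fragment without competing alkenes and sets each centre by a reagent.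

**Alternative 2:** Cut C4a–C8a and C1–C2 in a cationic bicyclization. Forward key step: ionization of the acyclic tertiary allylic alcohol A2 to an allyl cation, ring A closure by the prenyl alkene, ring B closure by the trisubstituted alkene, proton loss. Both stereocentres arise in the first closure from an achiral chain with no handle for enantiocontrol. Proton loss from the doubly allylic CH2 competes with the cisoid closure. Cis versus trans fusion and the site of the final elimination are left to chance. The oxy-Cope route fixes all three by mechanism and ends in a triflate ready for coupling.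

**Alternative 3:** Cut C4a–C8a and C7–C8 in an intramolecular Diels–Alder reaction of tetraene A3. The dienophile is unactivated, so high temperature is needed. Nothing controls absolute configuration or cis/trans fusion. A3 already needs a stereodefined tetrasubstituted Z-alkene next to a quaternary carbon, which is as hard as ring B itself. The chosen plan runs the [4+2] step on the flat dienone 3 with ethylene and lets the [3,3] shift turn the bicycle into the octalin.

Key step: step 5

Assumption: (4S)-3-propanoyl-4-(propan-2-yl)-1,3-thiazolidine-2-thione (15) is taken as a purchasable reagent; it is otherwise one N-acylation from the commercial thione.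
Assumption: no catalytic asymmetric Diels–Alder reaction of a cyclohexa-2,4-dienone with an ethylene equivalent is established, so the absolute configuration of the octalin half is taken from a resolution of ketone 4 (step 3).

## Route

Step 1
Reactants: 1 2,6-dimethylphenol
Product: 3 2,6,6-trimethylcyclohexa-2,4-dien-1-one, via lithium 2,6-dimethylphenoxide 2 (not isolated)
Conditions: n-BuLi, toluene, 0 °C; MeI, sealed vessel, 120 °C
Reagents that add atoms: iodomethane, CI
Why: Alkylative dearomatization: the aggregated lithium phenoxide in a non-polar solvent is C-methylated at one of its two equivalent ortho carbons, and the linear dienone cannot re-aromatize because C6 is now quaternary; the O-methylated by-product is removed by distillation.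

Step 2
Reactants: 3 2,6,6-trimethylcyclohexa-2,4-dien-1-one
Product: 4 rac-1,3,3-trimethylbicyclo[2.2.2]oct-5-en-2-one
Conditions: ethylene (50 bar), toluene, 2,6-di-tert-butyl-4-methylphenol (trace), 160 °C, autoclave
Reagents that add atoms: ethylene, C=C
Why: Diels–Alder reaction of the cyclohexa-2,4-dienone as diene across C2 and C5; ethylene raises no regio- or endo/exo question, the rigid bicycle fixes the relative configuration of the bridgeheads, and dimerization of 3 is reversible at this temperature.

Step 3
Reactants: 4 rac-1,3,3-trimethylbicyclo[2.2.2]oct-5-en-2-one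
Product: 5 (1R,4S)-1,3,3-trimethylbicyclo[2.2.2]oct-5-en-2-one
Conditions: preparative supercritical-fluid chromatography, amylose tris(3,5-dimethylphenylcarbamate) phase, CO2/i-PrOH
Reagents that add atoms: none
Why: Resolution of a small rigid ketone two steps from a commodity phenol; only the (1R,4S) enantiomer, whose bridgehead C4 becomes C8a of the target, is carried on, and its configuration is to be confirmed by vibrational circular dichroism.

Step 4
Reactants: 5 (1R,4S)-1,3,3-trimethylbicyclo[2.2.2]oct-5-en-2-one
Product: 6 (1R,2S,4S)-1,3,3-trimethyl-2-(prop-1-en-2-yl)bicyclo[2.2.2]oct-5-en-2-ol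
Conditions: isopropenylmagnesium bromide, LaCl3·2LiCl, THF, 0 °C → rt; H2O
Reagents that add atoms: isopropenylmagnesium bromide, CC(=C)[Mg]Br
Why: Grignard 1,2-addition to a ketone that cannot enolize (both α-carbons are quaternary), helped by the oxophilic lanthanum salt; the nucleophile should enter from the face of the C5=C6 etheno bridge, which is less shielded than the ethano face, so the isopropenyl group lies syn to the ring alkene as the [3,3] shift requires.

Step 5
Reactants: 6 (1R,2S,4S)-1,3,3-trimethyl-2-(prop-1-en-2-yl)bicyclo[2.2.2]oct-5-en-2-ol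
Product: 9 (4aR,8aS)-1,1,3,6-tetramethyl-1,4,4a,7,8,8a-hexahydronaphthalen-2-yl trifluoromethanesulfonate, via potassium alkoxide 7 (not isolated), via potassium enolate 8 (not isolated)
Conditions: KH, 18-crown-6, THF, rt → 50 °C; PhNTf2, −78 → 0 °C; H2O
Reagents that add atoms: N-phenylbis(trifluoromethanesulfonimide), O=S(=O)(N(c1ccccc1)S(=O)(=O)C(F)(F)F)C(F)(F)F
Why: Deprotonation gives the crown-separated alkoxide 7, whose C1–C2 bond (between two fully substituted carbons and weakened by the oxyanion) breaks while the isopropenyl CH2 bonds to C5 of the etheno bridge in a concerted [3,3] shift through the boat array that the bicycle enforces. The closest known reaction type is the anionic oxy-Cope rearrangement of 2-alkenylbicyclo[2.2.2]oct-5-en-2-olates to cis-fused octalones, with O-sulfonylation of the enolate in the same flask. Ring B (C1, C2, C3, C4, C4a, C8a) is closed by the new C4–C4a bond through the six-centre sigmatropic transition state, not by an ionic ring closure; ring A is the cyclohexene of the bicycle, set free when the C1–C2 bridge bond is cut. The one new stereocentre, C4a, is set by suprafacial delivery of the alkenyl terminus to the face of C5 that looks toward the keto bridge, which places H-4a cis to H-8a; its absolute configuration follows from bridgehead C4 of 5, which becomes C8a unchanged. The ring A alkene ends at C5=C6 (the former bridgehead methyl carbon becomes C6) and enolate 8 is formed only between C2 and C3; both follow from the pericyclic electron flow, not from a choice made by a base. The step needs [3,3] shift over fragmentation–recombination ([1,3] shift) and O- over C-sulfonylation. The first is secured by the syn relation of alkenyl group and etheno bridge and by strain release of the bicycle, the second by the hard sulfonyl donor and the hindered tetrasubstituted enolate carbon.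

Step 6
Reactants: 10 geraniol
Product: 11 [(2R,3R)-3-methyl-3-(4-methylpent-3-en-1-yl)oxiran-2-yl]methanol
Conditions: Ti(OiPr)4 (5 mol %), D-(−)-diethyl tartrate (7 mol %), t-BuOOH, 4 Å molecular sieves, CH2Cl2, −20 °C
Reagents that add atoms: tert-butyl hydroperoxide, CC(C)(C)OO
Why: Sharpless asymmetric epoxidation; the allylic hydroxyl directs the titanium tartrate to the C2=C3 alkene only, and D-(−)-tartrate gives the (2R,3R) epoxide, which fixes the future quaternary peroxy carbon.

Step 7
Reactants: 11 [(2R,3R)-3-methyl-3-(4-methylpent-3-en-1-yl)oxiran-2-yl]methanol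
Product: 12 (2R,3S)-3-hydroperoxy-3,7-dimethyloct-6-ene-1,2-diol
Conditions: H2O2 (anhydrous, Et2O), H3PMo12O40 (cat.), rt
Reagents that add atoms: hydrogen peroxide, OO
Why: Acid-catalysed perhydrolysis of a trisubstituted epoxide: H2O2 opens the activated oxirane at the tertiary carbon with inversion (borderline SN2), which puts the peroxy oxygen on the face needed for dioxane C6; the remote prenyl alkene is far less reactive than the protonated epoxide.

Step 8
Reactants: 12 (2R,3S)-3-hydroperoxy-3,7-dimethyloct-6-ene-1,2-diol
Product: 14 (4R)-4-[(3S)-6-methoxy-3-methyl-1,2-dioxan-3-yl]-2,2-dimethyl-1,3-dioxolane (both epimers at the acetal carbon), via cyclic hemiperoxyacetal 13 (not isolated)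
Conditions: O3, pyridine, CH2Cl2, −78 °C; Me2C(OMe)2, MeOH, pyridinium p-toluenesulfonate, rt
Reagents that add atoms: 2,2-dimethoxypropane, COC(C)(C)OC; methanol, CO
Why: Pyridine-moderated ozonolysis cleaves the prenyl alkene to the aldehyde without a reductive work-up that would endanger the hydroperoxide, and the δ-hydroperoxy aldehyde closes to the six-membered hemiperoxyacetal 13. Mild acid then methylates the hemiperoxyacetal and ties the vicinal diol up as the acetonide so that it cannot form an internal bicyclic acetal; the acetal carbon may stay an epimer mixture because it is ionized in step 9.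

Step 9
Reactants: 14 (4R)-4-[(3S)-6-methoxy-3-methyl-1,2-dioxan-3-yl]-2,2-dimethyl-1,3-dioxolane; 15 (4S)-3-propanoyl-4-(propan-2-yl)-1,3-thiazolidine-2-thione
Product: 17 (4S)-3-[(2R)-2-{(3R,6S)-6-[(4R)-2,2-dimethyl-1,3-dioxolan-4-yl]-6-methyl-1,2-dioxan-3-yl}propanoyl]-4-(propan-2-yl)-1,3-thiazolidine-2-thione, via chlorotitanium enolate 16 (not isolated)
Conditions: 15, TiCl4, i-Pr2NEt, CH2Cl2, −78 °C; then 14, SnCl4, −78 → −40 °C; H2O
Reagents that add atoms: none
Why: Proposed new method: SnCl4 ionizes the methoxy group of the peroxyacetal to a cyclic peroxycarbenium ion, which the chelated (Z)-chlorotitanium enolate 16 captures at carbon through an open transition state; the closest known reaction types are the Lewis-acid-mediated addition of silyl ketene acetals to 3-alkoxy-1,2-dioxanes and the addition of titanium enolates of N-acyl thiazolidinethiones to dialkyl and cyclic acetals, which gives 2,3-anti adducts. The isopropyl group shields one enolate face and should set propanoate C2 as R, the anti topicity should set dioxane C3 as R, and axial attack on the half-chair that keeps the larger C6 substituent equatorial points the same way; tetravalent titanium and tin are not reducing, so the O–O bond should survive as it does in the silyl ketene acetal reactions.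

Step 10
Reactants: 17 (4S)-3-[(2R)-2-{(3R,6S)-6-[(4R)-2,2-dimethyl-1,3-dioxolan-4-yl]-6-methyl-1,2-dioxan-3-yl}propanoyl]-4-(propan-2-yl)-1,3-thiazolidine-2-thione
Product: 18 methyl (2R)-2-{(3R,6S)-6-[(4R)-2,2-dimethyl-1,3-dioxolan-4-yl]-6-methyl-1,2-dioxan-3-yl}propanoate
Conditions: MeOH, imidazole (cat.), CH2Cl2, rt
Reagents that add atoms: methanol, CO
Why: Acyl transfer from the activated thioimide to methanol under nearly neutral conditions releases the auxiliary and spares the β-peroxy ester from enolization.

Step 11
Reactants: 18 methyl (2R)-2-{(3R,6S)-6-[(4R)-2,2-dimethyl-1,3-dioxolan-4-yl]-6-methyl-1,2-dioxan-3-yl}propanoate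
Product: 19 methyl (2R)-2-[(3R,6S)-6-formyl-6-methyl-1,2-dioxan-3-yl]propanoate
Conditions: H5IO6, EtOAc, 0 °C → rt
Reagents that add atoms: none
Why: Periodic acid hydrolyses the terminal acetonide and cleaves the freed 1,2-diol in one flask (Malaprade cleavage); the aldehyde sits on the quaternary peroxy carbon and can neither enolize nor epimerize.

Step 12
Reactants: 19 methyl (2R)-2-[(3R,6S)-6-formyl-6-methyl-1,2-dioxan-3-yl]propanoate
Product: 20 methyl (2R)-2-[(3R,6S)-6-ethenyl-6-methyl-1,2-dioxan-3-yl]propanoate
Conditions: Ph3PCH3Br, KN(SiMe3)2, THF, −78 → 0 °C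
Reagents that add atoms: methyltriphenylphosphonium bromide, C[P+](c1ccccc1)(c1ccccc1)c1ccccc1.[Br-]
Why: Wittig methylenation; at low temperature the ylide should add to the aldehyde much faster than it deprotonates the α-branched ester, and phosphorus ylides, unlike phosphines, are expected to leave a dialkyl peroxide alone.

Step 13
Reactants: 20 methyl (2R)-2-[(3R,6S)-6-ethenyl-6-methyl-1,2-dioxan-3-yl]propanoate; 9 (4aR,8aS)-1,1,3,6-tetramethyl-1,4,4a,7,8,8a-hexahydronaphthalen-2-yl trifluoromethanesulfonate
Product: 22 methyl (2R)-2-[(3R,6R)-6-methyl-6-{2-[(4aR,8aS)-1,1,3,6-tetramethyl-1,4,4a,7,8,8a-hexahydronaphthalen-2-yl]ethyl}-1,2-dioxan-3-yl]propanoate, via B-alkyl borane 21 (not isolated)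
Conditions: 20, 9-borabicyclo[3.3.1]nonane, THF, 0 °C → rt; then 9, Pd(dppf)Cl2 (5 mol %), AsPh3, K3PO4 (aq), DMF, 50 °C
Reagents that add atoms: none
Why: Anti-Markovnikov hydroboration of the monosubstituted alkene and B-alkyl Suzuki–Miyaura coupling with the enol triflate join the linker CH2 to octalin C2 without touching a stereocentre. Cyclohexenyl triflates with this 2,6,6-substitution are known partners, and 1,2-dioxanes have precedent for surviving this borane and palladium-catalysed coupling, since oxidative addition of zerovalent palladium to a triflate is faster than its reaction with a dialkyl peroxide.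

Step 14
Reactants: 22 methyl (2R)-2-[(3R,6R)-6-methyl-6-{2-[(4aR,8aS)-1,1,3,6-tetramethyl-1,4,4a,7,8,8a-hexahydronaphthalen-2-yl]ethyl}-1,2-dioxan-3-yl]propanoate
Product: 23 (2R)-2-[(3R,6R)-6-methyl-6-{2-[(4aR,8aS)-1,1,3,6-tetramethyl-1,4,4a,7,8,8a-hexahydronaphthalen-2-yl]ethyl}-1,2-dioxan-3-yl]propanoic acid
Conditions: LiOH, THF/H2O, 0 °C; cold 1 M HCl to pH 3
Reagents that add atoms: lithium hydroxide, [Li+].[OH-]
Why: Saponification at low temperature; the α-methyl group slows enolization, so hydrolysis should outrun retro-oxa-Michael opening of the β-peroxy ester, and no stereocentre changes if C2 is not deprotonated.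

## Compound list

1 | 2,6-dimethylphenol | Cc1cccc(C)c1O | starting material
2 | lithium 2,6-dimethylphenoxide | Cc1cccc(C)c1[O-].[Li+] | intermediate
3 | 2,6,6-trimethylcyclohexa-2,4-dien-1-one | CC1=CC=CC(C)(C)C1=O | intermediate
4 | rac-1,3,3-trimethylbicyclo[2.2.2]oct-5-en-2-one (racemate) | CC12C=CC(CC1)C(C)(C)C2=O | intermediate
5 | (1R,4S)-1,3,3-trimethylbicyclo[2.2.2]oct-5-en-2-one | C[C@]12C=C[C@H](CC1)C(C)(C)C2=O | intermediate
6 | (1R,2S,4S)-1,3,3-trimethyl-2-(prop-1-en-2-yl)bicyclo[2.2.2]oct-5-en-2-ol | C[C@]12C=C[C@H](CC1)C(C)(C)[C@@]2(O)C(C)=C | intermediate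
7 | potassium (1R,2S,4S)-1,3,3-trimethyl-2-(prop-1-en-2-yl)bicyclo[2.2.2]oct-5-en-2-olate | C[C@]12C=C[C@H](CC1)C(C)(C)[C@@]2([O-])C(C)=C.[K+] | intermediate
8 | potassium (4aR,8aS)-1,1,3,6-tetramethyl-1,4,4a,7,8,8a-hexahydronaphthalen-2-olate | CC1=C[C@H]2CC(C)=C([O-])C(C)(C)[C@H]2CC1.[K+] | intermediate
9 | (4aR,8aS)-1,1,3,6-tetramethyl-1,4,4a,7,8,8a-hexahydronaphthalen-2-yl trifluoromethanesulfonate | CC1=C[C@H]2CC(C)=C(OS(=O)(=O)C(F)(F)F)C(C)(C)[C@H]2CC1 | intermediate
10 | geraniol | CC(C)=CCC/C(C)=C/CO | starting material
11 | [(2R,3R)-3-methyl-3-(4-methylpent-3-en-1-yl)oxiran-2-yl]methanol | OC[C@H]1O[C@]1(C)CCC=C(C)C | intermediate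
12 | (2R,3S)-3-hydroperoxy-3,7-dimethyloct-6-ene-1,2-diol | OC[C@@H](O)[C@@](C)(OO)CCC=C(C)C | intermediate
13 | (6S)-6-[(1R)-1,2-dihydroxyethyl]-6-methyl-1,2-dioxan-3-ol (C3 epimers) | OC[C@@H](O)[C@]1(C)CCC(O)OO1 | intermediate
14 | (4R)-4-[(3S)-6-methoxy-3-methyl-1,2-dioxan-3-yl]-2,2-dimethyl-1,3-dioxolane (epimers at the acetal carbon) | CC1(C)OC[C@@H](O1)[C@]2(C)CCC(OC)OO2 | intermediate
15 | (4S)-3-propanoyl-4-(propan-2-yl)-1,3-thiazolidine-2-thione | CCC(=O)N1C(=S)SC[C@@H]1C(C)C | starting material
16 | (Z)-chlorotitanium enolate of 15 | C/C=C(\O[Ti](Cl)(Cl)Cl)N1C(=S)SC[C@@H]1C(C)C | intermediate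
17 | (4S)-3-[(2R)-2-{(3R,6S)-6-[(4R)-2,2-dimethyl-1,3-dioxolan-4-yl]-6-methyl-1,2-dioxan-3-yl}propanoyl]-4-(propan-2-yl)-1,3-thiazolidine-2-thione | CC1(C)OC[C@@H](O1)[C@]2(C)CC[C@H]([C@@H](C)C(=O)N3C(=S)SC[C@@H]3C(C)C)OO2 | intermediate
18 | methyl (2R)-2-{(3R,6S)-6-[(4R)-2,2-dimethyl-1,3-dioxolan-4-yl]-6-methyl-1,2-dioxan-3-yl}propanoate | CC1(C)OC[C@@H](O1)[C@]2(C)CC[C@H]([C@@H](C)C(=O)OC)OO2 | intermediate
19 | methyl (2R)-2-[(3R,6S)-6-formyl-6-methyl-1,2-dioxan-3-yl]propanoate | O=C[C@]1(C)CC[C@H]([C@@H](C)C(=O)OC)OO1 | intermediate
20 | methyl (2R)-2-[(3R,6S)-6-ethenyl-6-methyl-1,2-dioxan-3-yl]propanoate | C=C[C@]1(C)CC[C@H]([C@@H](C)C(=O)OC)OO1 | intermediate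
21 | methyl (2R)-2-{(3R,6R)-6-[2-(9-borabicyclo[3.3.1]nonan-9-yl)ethyl]-6-methyl-1,2-dioxan-3-yl}propanoate | B1(CC[C@]2(C)CC[C@H]([C@@H](C)C(=O)OC)OO2)C3CCCC1CCC3 | intermediate
22 | methyl (2R)-2-[(3R,6R)-6-methyl-6-{2-[(4aR,8aS)-1,1,3,6-tetramethyl-1,4,4a,7,8,8a-hexahydronaphthalen-2-yl]ethyl}-1,2-dioxan-3-yl]propanoate | CC1=C[C@H]2CC(C)=C(CC[C@]3(C)CC[C@H]([C@@H](C)C(=O)OC)OO3)C(C)(C)[C@H]2CC1 | intermediate
23 | (2R)-2-[(3R,6R)-6-methyl-6-{2-[(4aR,8aS)-1,1,3,6-tetramethyl-1,4,4a,7,8,8a-hexahydronaphthalen-2-yl]ethyl}-1,2-dioxan-3-yl]propanoic acid | CC1=C[C@H]2CC(C)=C(CC[C@]3(C)CC[C@H]([C@@H](C)C(=O)O)OO3)C(C)(C)[C@H]2CC1 | target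

## Step count and least certain steps

Total: 14 steps (steps 1–5 octalin branch, steps 6–12 dioxane branch, steps 13–14 union and release). Longest linear sequence: 9 steps (steps 6–14, from geraniol); the octalin branch joins at step 13.

**Step 9 (Proposed new method).** Three things may go wrong. The enolate may be oxidized by the Lewis-acid-activated peroxide. Ionization may occur at the wrong oxygen (ring peroxide or acetonide) and open the dioxane. Addition to the ring-constrained peroxycarbenium ion may follow syn instead of anti topicity and give the wrong C3. The fallback uses known chemistry and sets out from 14: TiCl4-mediated Mukaiyama-type addition of (E)-1-methoxy-1-(trimethylsilyloxy)prop-1-ene, a reaction established on 3-alkoxy-1,2-dioxanes, gives the methyl ester directly. Axial attack should favour the wanted C3 configuration, and the C2 epimer is removed by chromatography. This route returns at 18 and makes no new compound (F0).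

**Step 5 (key step).** The alkoxide may fragment and recombine to the [1,3]-shift isomer, and minor alkenyl-anti material from step 4 cannot rearrange at all. O-sulfonylation of the hindered enolate may be incomplete. The fallback sets out from 6: silylation gives the O-trimethylsilyl ether of 6 F1. A neutral thermal siloxy-Cope rearrangement (220–250 °C, sealed tube), which avoids ionic fragmentation, gives the trimethylsilyl enol ether of the octalone F2. MeLi then frees the lithium enolate, which is trapped by PhNTf2; the route returns at 9.

**Step 2.** Dimerization or thermal decomposition of 3 may outrun the slow cycloaddition of unactivated ethylene. The fallback sets out from 3: phenyl vinyl sulfone serves as an ethylene equivalent (toluene, 110 °C) and gives the phenylsulfonyl adduct F3 as a mixture of regio- and stereoisomers that all converge. Sodium amalgam (6 % Na in Hg), Na2HPO4, MeOH removes the sulfonyl group; the route returns at 4.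

**Step 13.** Oxidative addition and transmetalation at the hindered tetrasubstituted triflate may be slow, which would let zerovalent palladium or the borane attack the O–O bond or let the alkylborane protodeboronate. The fallback sets out from 9 and 19 and moves the palladium step to before the peroxide is present:
- Stille coupling of 9 with Bu3SnCH2OH (Pd(PPh3)4, LiCl) gives the allylic alcohol F4.
- PPh3·HBr gives the allylic triphenylphosphonium bromide F5.
- Wittig reaction of F5 (KN(SiMe3)2) with aldehyde 19 gives the diene ester F6.
- Diimide (potassium azodicarboxylate, AcOH) reduces only the disubstituted alkene; the route returns at 22 and step 12 is not needed.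

**Step 14.** Hydroxide may open the β-peroxy ester by retro-oxa-Michael reaction (with loss of the C2/C3 configuration) or trigger Kornblum–DeLaMare cleavage at C3–H. The fallback sets out from 17 and avoids any ester:
- LiOH/H2O2 at 0 °C cleaves the thioimide quickly to the acetonide acid F7.
- H5IO6 gives the formyl acid F8.
- Wittig methylenation with two equivalents of ylide gives the vinyl acid F9.
- Hydroboration with an extra equivalent of 9-borabicyclo[3.3.1]nonane and coupling with 9 as in step 13 give 23 directly; the carboxylate cannot enolize toward elimination.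

## Further compounds

F0 | step 9 | none | none
F1 | step 5 | O-trimethylsilyl ether of 6 | C[C@]12C=C[C@H](CC1)C(C)(C)[C@@]2(O[Si](C)(C)C)C(C)=C
F2 | step 5 | trimethylsilyl enol ether of the octalone | CC1=C[C@H]2CC(C)=C(O[Si](C)(C)C)C(C)(C)[C@H]2CC1
F3 | step 2 | phenylsulfonyl adduct, rac-1,3,3-trimethyl-7-(phenylsulfonyl)bicyclo[2.2.2]oct-5-en-2-one (one regioisomer shown) | CC12C=CC(CC1S(=O)(=O)c3ccccc3)C(C)(C)C2=O
F4 | step 13 | allylic alcohol, [(4aR,8aS)-1,1,3,6-tetramethyl-1,4,4a,7,8,8a-hexahydronaphthalen-2-yl]methanol | CC1=C[C@H]2CC(C)=C(CO)C(C)(C)[C@H]2CC1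
F5 | step 13 | allylic triphenylphosphonium bromide | CC1=C[C@H]2CC(C)=C(C[P+](c3ccccc3)(c3ccccc3)c3ccccc3)C(C)(C)[C@H]2CC1.[Br-]
F6 | step 13 | diene ester (E/Z mixture at the new alkene) | CC1=C[C@H]2CC(C)=C(C=C[C@]3(C)CC[C@H]([C@@H](C)C(=O)OC)OO3)C(C)(C)[C@H]2CC1
F7 | step 14 | acetonide acid, (2R)-2-{(3R,6S)-6-[(4R)-2,2-dimethyl-1,3-dioxolan-4-yl]-6-methyl-1,2-dioxan-3-yl}propanoic acid | CC1(C)OC[C@@H](O1)[C@]2(C)CC[C@H]([C@@H](C)C(=O)O)OO2
F8 | step 14 | formyl acid, (2R)-2-[(3R,6S)-6-formyl-6-methyl-1,2-dioxan-3-yl]propanoic acid | O=C[C@]1(C)CC[C@H]([C@@H](C)C(=O)O)OO1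
F9 | step 14 | vinyl acid, (2R)-2-[(3R,6S)-6-ethenyl-6-methyl-1,2-dioxan-3-yl]propanoic acid | C=C[C@]1(C)CC[C@H]([C@@H](C)C(=O)O)OO1
A1 | alternative 1 | methyl (2E)-6-hydroperoxy-2,6-dimethyl-8-[(4aR,8aS)-1,1,3,6-tetramethyl-1,4,4a,7,8,8a-hexahydronaphthalen-2-yl]oct-2-enoate | CC1=C[C@H]2CC(C)=C(CCC(C)(OO)CC/C=C(\C)C(=O)OC)C(C)(C)[C@H]2CC1
A2 | alternative 2 | (7E,10E)-13-{[tert-butyl(dimethyl)silyl]oxy}-2,6,10-trimethyltrideca-2,7,10-trien-6-ol | CC(C)=CCCC(C)(O)/C=C/C/C(C)=C/CCO[Si](C)(C)C(C)(C)C
A3 | alternative 3 | (4Z,7E)-4-(2-{[tert-butyl(dimethyl)silyl]oxy}ethyl)-3,3,5,9-tetramethyldeca-1,4,7,9-tetraene | C=CC(C)(C)/C(CCO[Si](C)(C)C(C)(C)C)=C(/C)C/C=C/C(C)=C
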